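**Retrosynthetic overview**
1. C4–O last: target 22 ⇐ hydrogenation of isopropenyl alcohol 21 ⇐ SeO2 allylic hydroxylation of bicycle 18 (ene/[2,3] at the isopropenyl group, oxygen to the α face).
2. Seven-membered ring ⇐ ring-closing metathesis of triene 17 (C8=C9). Ring order: cyclopentane first (step 2), cycloheptene last (step 8).
3. C10–O ⇐ ligand-controlled Pd-catalysed allylic C–H acyloxylation of the allyl arm with isovaleric acid (new). C6–O ⇐ Mitsunobu inversion with unprotected 4-hydroxybenzoic acid.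
4. C6–C7 ⇐ methallylboration of aldehyde 10. Quaternary C1 ⇐ allylboration, then anionic oxy-Cope rearrangement, of enal 4.
5. Enal 4 ⇐ (S)-limonene by ozonolysis and aldol ring contraction.

Assumption and convention: commercial (S)-(−)-limonene is used at the enantiomeric purity supplied (about 97% ee or better); positions follow daucane numbering (C1 quaternary ring-fusion carbon, C4 isopropyl carbinol, C5 ring-fusion CH, C6 benzoate carbon, C8=C9 ring alkene, C10 isovalerate carbon), α = face of H5, β = face of the C1 methyl.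

Step 1
Reactants: 1 (S)-(−)-limonene
Product: 3 (3S)-6-oxo-3-(prop-1-en-2-yl)heptanal, via secondary ozonide 2 (not isolated)
Conditions: O3 (1.0 equiv), CH2Cl2, −78 °C; then Me2S, −78 °C to rt
Reagents that add atoms: ozone, [O-][O+]=O
Why: Ozonolysis with one equivalent of ozone cleaves the electron-richer trisubstituted ring alkene in preference to the 1,1-disubstituted isopropenyl group, and the stereocentre is not touched.

Step 2
Reactants: 3 (3S)-6-oxo-3-(prop-1-en-2-yl)heptanal
Product: 4 (5R)-2-methyl-5-(prop-1-en-2-yl)cyclopent-1-ene-1-carbaldehyde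
Conditions: piperidine (0.2 equiv), AcOH (0.2 equiv), benzene, reflux, Dean–Stark
Reagents that add atoms: none
Why: Enamine-mediated intramolecular aldol condensation, in which the aldehyde α-carbon attacks the methyl ketone to close the five-membered ring and dehydration gives the conjugated enal; the stereocentre is not enolisable and is kept.

Step 3
Reactants: 4 (5R)-2-methyl-5-(prop-1-en-2-yl)cyclopent-1-ene-1-carbaldehyde; 5 allylboronic acid pinacol ester
Product: 7 (1S)-1-[(5R)-2-methyl-5-(prop-1-en-2-yl)cyclopent-1-en-1-yl]but-3-en-1-ol, via boronate ester 6 (not isolated)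
Conditions: 5 (1.3 equiv), (S)-TRIP phosphoric acid (5 mol %), toluene, −30 °C; aqueous NaHCO3 work-up
Reagents that add atoms: 5 allylboronic acid pinacol ester, C=CCB1OC(C)(C)C(C)(C)O1
Why: Chiral phosphoric acid-catalysed allylboration through a closed chair transition state, in which the (S) acid sends the allyl group to the Si face and gives the 1S carbinol under catalyst control.

Step 4
Reactants: 7 (1S)-1-[(5R)-2-methyl-5-(prop-1-en-2-yl)cyclopent-1-en-1-yl]but-3-en-1-ol
Product: 10 (1S,2R,5S)-2-methyl-2-(prop-2-en-1-yl)-5-(prop-1-en-2-yl)cyclopentane-1-carbaldehyde, via potassium alkoxide 8 (not isolated), via potassium enolate 9 (not isolated)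
Conditions: KH (1.5 equiv), 18-crown-6 (1.5 equiv), THF, 0 °C to rt; inverse quench into AcOH–THF, −78 °C
Reagents that add atoms: none
Why: Anionic oxy-Cope rearrangement in which the 1S alkoxide sits equatorial in the chair transition state (forced by the cis methyl on the ring alkene), so the allyl terminus bonds to C1 on the α face anti to the isopropenyl group and creates the quaternary centre, and kinetic C-protonation of enolate 9 from the same α face (anti to isopropenyl and methyl) sets C5.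

Step 5
Reactants: 10 (1S,2R,5S)-2-methyl-2-(prop-2-en-1-yl)-5-(prop-1-en-2-yl)cyclopentane-1-carbaldehyde; 11 2-methylallylboronic acid pinacol ester
Product: 13 (1S)-3-methyl-1-[(1S,2R,5S)-2-methyl-2-(prop-2-en-1-yl)-5-(prop-1-en-2-yl)cyclopentyl]but-3-en-1-ol, via boronate ester 12 (not isolated)
Conditions: 11 (1.5 equiv), (S)-TRIP phosphoric acid (10 mol %), toluene, −30 °C; aqueous work-up
Reagents that add atoms: 11 2-methylallylboronic acid pinacol ester, CC(=C)CB1OC(C)(C)C(C)(C)O1
Why: Phosphoric acid-catalysed allylboration on the Si face, matched with Felkin–Anh addition anti to the quaternary carbon, gives the 1S carbinol (the C6 epimer of the target), and the base-free conditions avoid epimerisation of the α-stereocentre.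

Step 6
Reactants: 13 (1S)-3-methyl-1-[(1S,2R,5S)-2-methyl-2-(prop-2-en-1-yl)-5-(prop-1-en-2-yl)cyclopentyl]but-3-en-1-ol; 14 4-hydroxybenzoic acid
Product: 15 (1R)-3-methyl-1-[(1S,2R,5S)-2-methyl-2-(prop-2-en-1-yl)-5-(prop-1-en-2-yl)cyclopentyl]but-3-en-1-yl 4-hydroxybenzoate
Conditions: PPh3 (2 equiv), DIAD (2 equiv), 14 (2 equiv), THF, 0 °C to rt
Reagents that add atoms: 14 4-hydroxybenzoic acid, OC(=O)c1ccc(O)cc1
Why: Mitsunobu esterification, in which SN2 displacement of the alkoxyphosphonium by the carboxylate inverts C6 to the R configuration of the target and the carboxylic acid (pKa about 4.5) reacts in preference to the phenol (pKa about 9), so no phenol protection is needed.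

Step 7
Reactants: 15 (1R)-3-methyl-1-[(1S,2R,5S)-2-methyl-2-(prop-2-en-1-yl)-5-(prop-1-en-2-yl)cyclopentyl]but-3-en-1-yl 4-hydroxybenzoate; 16 3-methylbutanoic acid
Product: 17 (1R)-3-methyl-1-[(1S,2S,5S)-2-methyl-2-[(1S)-1-(3-methylbutanoyloxy)prop-2-en-1-yl]-5-(prop-1-en-2-yl)cyclopentyl]but-3-en-1-yl 4-hydroxybenzoate
Conditions: Pd(OAc)2 (10 mol %), (S,S)-aryl sulfoxide–oxazoline ligand (12 mol %), 2,6-dimethyl-1,4-benzoquinone (1.5 equiv), 16 (4 equiv), toluene, 45 °C
Reagents that add atoms: 16 3-methylbutanoic acid, CC(C)CC(=O)O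
Why: Proposed new method: ligand-controlled, branched-selective allylic C–H acyloxylation of the only terminal monosubstituted olefin, in which divalent palladium cleaves a C10–H bond by carboxylate-assisted deprotonation to a π-allyl complex (the two 1,1-disubstituted olefins do not bind), quinone coordination triggers inner-sphere C–O reductive elimination of isovalerate at the internal terminus from the σ-allyl isomer with palladium on the unhindered CH2, and the chiral sulfoxide–oxazoline ligand (antipode to be fixed by screening) selects the π-allyl face so that C10 forms as S next to the quaternary carbon; the closest known reaction type is the Pd(OAc)2/sulfoxide/benzoquinone branched allylic C–H esterification of terminal olefins with carboxylic acids (White-type), which has no reliable catalyst control in the intermolecular case and has not been shown at a neopentylic position.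

Step 8
Reactants: 17 (1R)-3-methyl-1-[(1S,2S,5S)-2-methyl-2-[(1S)-1-(3-methylbutanoyloxy)prop-2-en-1-yl]-5-(prop-1-en-2-yl)cyclopentyl]but-3-en-1-yl 4-hydroxybenzoate
Product: 18 (3S,3aS,4R,8S,8aS)-6,8a-dimethyl-8-(3-methylbutanoyloxy)-3-(prop-1-en-2-yl)-1,2,3,3a,4,5,8,8a-octahydroazulen-4-yl 4-hydroxybenzoate
Conditions: second-generation Hoveyda–Grubbs catalyst RuCl2(H2IMes)(=CH-C6H4-2-OiPr) (10 mol %), toluene (2 mM), 80 °C
Reagents that add atoms: none
Why: Ring-closing olefin metathesis between the vinyl and methallyl arms (trans on the cyclopentane) closes the trans-fused trisubstituted cycloheptene, while the isopropenyl group cannot reach the vinyl arm (trans across the ring) and its closure with the methallyl arm would need a tetrasubstituted alkene.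

Step 9
Reactants: 18 (3S,3aS,4R,8S,8aS)-6,8a-dimethyl-8-(3-methylbutanoyloxy)-3-(prop-1-en-2-yl)-1,2,3,3a,4,5,8,8a-octahydroazulen-4-yl 4-hydroxybenzoate
Product: 21 (3R,3aS,4R,8S,8aS)-3-hydroxy-6,8a-dimethyl-8-(3-methylbutanoyloxy)-3-(prop-1-en-2-yl)-1,2,3,3a,4,5,8,8a-octahydroazulen-4-yl 4-hydroxybenzoate, via allylseleninic acid 19 (not isolated), via divalent selenium ester 20 (not isolated)
Conditions: SeO2 (0.5 equiv), t-BuOOH (3 equiv), CH2Cl2, rt
Reagents that add atoms: selenium dioxide, O=[Se]=O; tert-butyl hydroperoxide, CC(C)(C)OO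
Why: Selenium dioxide allylic hydroxylation (ene reaction at the isopropenyl group with loss of the ring methine hydrogen, then [2,3]-sigmatropic shift, as in limonene to p-mentha-1,8-dien-4-ol), in which C4 is sp2 in 19 so the oxygen is delivered to the open α face, anti to the C6 ester and the angular methyl and cis to H5, while the ring alkene is deactivated by its allylic ester.

Step 10
Reactants: 21 (3R,3aS,4R,8S,8aS)-3-hydroxy-6,8a-dimethyl-8-(3-methylbutanoyloxy)-3-(prop-1-en-2-yl)-1,2,3,3a,4,5,8,8a-octahydroazulen-4-yl 4-hydroxybenzoate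
Product: 22 (3S,3aS,4R,8S,8aS)-3-hydroxy-6,8a-dimethyl-8-(3-methylbutanoyloxy)-3-(propan-2-yl)-1,2,3,3a,4,5,8,8a-octahydroazulen-4-yl 4-hydroxybenzoate (CNP0086724.2)
Conditions: H2 (1 atm), RhCl(PPh3)3 (10 mol %), benzene–EtOH (1:1), rt
Reagents that add atoms: none
Why: Homogeneous hydrogenation with Wilkinson's catalyst reduces the 1,1-disubstituted isopropenyl alkene far faster than the trisubstituted, ester-flanked ring alkene, and no stereocentre is formed.

**Compound list**
1 | (S)-(−)-limonene, (4S)-1-methyl-4-(prop-1-en-2-yl)cyclohex-1-ene | CC1=CC[C@H](CC1)C(C)=C | starting material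
2 | secondary ozonide (1,2,4-trioxolane) across the former ring alkene of 1, C4 stereocentre unchanged | CC12CC[C@H](C(C)=C)CC(OO1)O2 | intermediate (not isolated)
3 | (3S)-6-oxo-3-(prop-1-en-2-yl)heptanal | CC(=O)CC[C@@H](CC=O)C(C)=C | intermediate
4 | (5R)-2-methyl-5-(prop-1-en-2-yl)cyclopent-1-ene-1-carbaldehyde | CC1=C(C=O)[C@@H](C(C)=C)CC1 | intermediate
5 | allylboronic acid pinacol ester | C=CCB1OC(C)(C)C(C)(C)O1 | starting material
6 | pinacol boronate (O–B ester) of alcohol 7 | CC1=C([C@@H](OB2OC(C)(C)C(C)(C)O2)CC=C)[C@@H](C(C)=C)CC1 | intermediate (not isolated)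
7 | (1S)-1-[(5R)-2-methyl-5-(prop-1-en-2-yl)cyclopent-1-en-1-yl]but-3-en-1-ol | CC1=C([C@@H](O)CC=C)[C@@H](C(C)=C)CC1 | intermediate
8 | potassium alkoxide of 7 | CC1=C([C@@H]([O-])CC=C)[C@@H](C(C)=C)CC1.[K+] | intermediate (not isolated)
9 | potassium enolate of aldehyde 10 | C=CC[C@@]1(C)CC[C@H](C(C)=C)C1=C[O-].[K+] | intermediate (not isolated)
10 | (1S,2R,5S)-2-methyl-2-(prop-2-en-1-yl)-5-(prop-1-en-2-yl)cyclopentane-1-carbaldehyde | C=CC[C@@]1(C)CC[C@H](C(C)=C)[C@@H]1C=O | intermediate
11 | 2-methylallylboronic acid pinacol ester | CC(=C)CB1OC(C)(C)C(C)(C)O1 | starting material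
12 | pinacol boronate (O–B ester) of alcohol 13 | C=CC[C@@]1(C)CC[C@H](C(C)=C)[C@@H]1[C@@H](OB2OC(C)(C)C(C)(C)O2)CC(C)=C | intermediate (not isolated)
13 | (1S)-3-methyl-1-[(1S,2R,5S)-2-methyl-2-(prop-2-en-1-yl)-5-(prop-1-en-2-yl)cyclopentyl]but-3-en-1-ol | C=CC[C@@]1(C)CC[C@H](C(C)=C)[C@@H]1[C@@H](O)CC(C)=C | intermediate
14 | 4-hydroxybenzoic acid | OC(=O)c1ccc(O)cc1 | starting material
15 | (1R)-3-methyl-1-[(1S,2R,5S)-2-methyl-2-(prop-2-en-1-yl)-5-(prop-1-en-2-yl)cyclopentyl]but-3-en-1-yl 4-hydroxybenzoate | C=CC[C@@]1(C)CC[C@H](C(C)=C)[C@@H]1[C@H](OC(=O)c2ccc(O)cc2)CC(C)=C | intermediate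
16 | 3-methylbutanoic acid (isovaleric acid) | CC(C)CC(=O)O | starting material
17 | (1R)-3-methyl-1-[(1S,2S,5S)-2-methyl-2-[(1S)-1-(3-methylbutanoyloxy)prop-2-en-1-yl]-5-(prop-1-en-2-yl)cyclopentyl]but-3-en-1-yl 4-hydroxybenzoate | C=C[C@H](OC(=O)CC(C)C)[C@@]1(C)CC[C@H](C(C)=C)[C@@H]1[C@H](OC(=O)c2ccc(O)cc2)CC(C)=C | intermediate
18 | (3S,3aS,4R,8S,8aS)-6,8a-dimethyl-8-(3-methylbutanoyloxy)-3-(prop-1-en-2-yl)-1,2,3,3a,4,5,8,8a-octahydroazulen-4-yl 4-hydroxybenzoate | CC1=C[C@H](OC(=O)CC(C)C)[C@@]2(C)CC[C@H](C(C)=C)[C@@H]2[C@H](OC(=O)c2ccc(O)cc2)C1 | intermediate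
19 | allylseleninic acid from 18 (C3 of the azulene is sp2, C3=C(CH3)CH2Se(=O)OH; other centres as in 18) | CC1=C[C@H](OC(=O)CC(C)C)[C@@]2(C)CCC(=C(C)C[Se](=O)O)[C@@H]2[C@H](OC(=O)c2ccc(O)cc2)C1 | intermediate (not isolated)
20 | divalent selenium ester (C3–O–Se–OH) of alcohol 21 | CC1=C[C@H](OC(=O)CC(C)C)[C@@]2(C)CC[C@](O[Se]O)(C(C)=C)[C@@H]2[C@H](OC(=O)c2ccc(O)cc2)C1 | intermediate (not isolated)
21 | (3R,3aS,4R,8S,8aS)-3-hydroxy-6,8a-dimethyl-8-(3-methylbutanoyloxy)-3-(prop-1-en-2-yl)-1,2,3,3a,4,5,8,8a-octahydroazulen-4-yl 4-hydroxybenzoate | CC1=C[C@H](OC(=O)CC(C)C)[C@@]2(C)CC[C@](O)(C(C)=C)[C@@H]2[C@H](OC(=O)c2ccc(O)cc2)C1 | intermediate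
22 | (3S,3aS,4R,8S,8aS)-3-hydroxy-6,8a-dimethyl-8-(3-methylbutanoyloxy)-3-(propan-2-yl)-1,2,3,3a,4,5,8,8a-octahydroazulen-4-yl 4-hydroxybenzoate | CC1=C[C@H](OC(=O)CC(C)C)[C@@]2(C)CC[C@](O)(C(C)C)[C@@H]2[C@H](OC(=O)c2ccc(O)cc2)C1 | target

**Step count and risks**
Total: 10 steps. Longest linear sequence: 10 steps from 1; compounds 5, 11, 14 and 16 are bought.

Three steps most likely to fail, in step order:

Step 6 (Mitsunobu at a hindered homoallylic carbinol; elimination to a conjugated diene may compete). The fallback sets out from aldehyde 10 and avoids inversion. Methallylboration of 10 with 11 under the enantiomeric (R)-TRIP phosphoric acid gives the (1R)-alcohol F1, which already has the C6 configuration of the target. Acylation with 4-(acetyloxy)benzoyl chloride (pyridine, DMAP, CH2Cl2) gives the acetate-protected benzoate F2. Pyrrolidine (CH2Cl2, 0 °C) removes only the aryl acetate, and the route is rejoined at 15.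

Step 7 (the new C–H acyloxylation; the neopentylic position may give the linear ester or poor diastereoselectivity). The fallback uses known chemistry, sets out from 15 and closes the ring first. Ring-closing metathesis of 15 with the same Ru catalyst gives the C10-methylene bicycle F3. Allylic oxidation with Rh2(cap)4 (dirhodium tetracaprolactamate, 1 mol %) and t-BuOOH gives the C10 enone F4; C7 is deactivated by the neighbouring ester. Luche reduction (NaBH4, CeCl3·7H2O, MeOH, −78 °C) adds hydride from the α face, anti to the angular methyl, and gives the 10β-allylic alcohol F5. Isovaleric anhydride, DMAP and Et3N acylate both the C10 hydroxyl and the phenol to give the bis-isovalerate F6. Pyrrolidine (CH2Cl2, 0 °C) cleaves only the aryl ester, and the route is rejoined at 18.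

Step 9 (the ene reaction may take a methyl hydrogen instead of the ring methine, or touch the ring alkene or the phenol). The fallback sets out from 18. Hydrogen-atom-transfer isomerisation with Co(salen)Cl (trivalent cobalt, salen = N,N'-bis(3,5-di-tert-butylsalicylidene)-1,2-cyclohexanediamine) and catalytic PhSiH3 moves the isopropenyl double bond to the tetrasubstituted isopropylidene compound F7. Schenck ene reaction with singlet oxygen (O2, tetraphenylporphyrin, visible light, CH2Cl2, 0 °C) on this most electron-rich alkene gives the tertiary allylic hydroperoxide F8, with oxygen on the α face. Reduction with PPh3 returns the route at 21.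

**Further compounds**
F1 | step 6 | (1R)-3-methyl-1-[(1S,2R,5S)-2-methyl-2-(prop-2-en-1-yl)-5-(prop-1-en-2-yl)cyclopentyl]but-3-en-1-ol | C=CC[C@@]1(C)CC[C@H](C(C)=C)[C@@H]1[C@H](O)CC(C)=C
F2 | step 6 | (1R)-3-methyl-1-[(1S,2R,5S)-2-methyl-2-(prop-2-en-1-yl)-5-(prop-1-en-2-yl)cyclopentyl]but-3-en-1-yl 4-(acetyloxy)benzoate | C=CC[C@@]1(C)CC[C@H](C(C)=C)[C@@H]1[C@H](OC(=O)c2ccc(OC(C)=O)cc2)CC(C)=C
F3 | step 7 | (3S,3aS,4R,8aR)-6,8a-dimethyl-3-(prop-1-en-2-yl)-1,2,3,3a,4,5,8,8a-octahydroazulen-4-yl 4-hydroxybenzoate | CC1=CC[C@@]2(C)CC[C@H](C(C)=C)[C@@H]2[C@H](OC(=O)c2ccc(O)cc2)C1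
F4 | step 7 | (3S,3aS,4R,8aS)-6,8a-dimethyl-8-oxo-3-(prop-1-en-2-yl)-1,2,3,3a,4,5,8,8a-octahydroazulen-4-yl 4-hydroxybenzoate | CC1=CC(=O)[C@@]2(C)CC[C@H](C(C)=C)[C@@H]2[C@H](OC(=O)c2ccc(O)cc2)C1
F5 | step 7 | (3S,3aS,4R,8S,8aS)-8-hydroxy-6,8a-dimethyl-3-(prop-1-en-2-yl)-1,2,3,3a,4,5,8,8a-octahydroazulen-4-yl 4-hydroxybenzoate | CC1=C[C@H](O)[C@@]2(C)CC[C@H](C(C)=C)[C@@H]2[C@H](OC(=O)c2ccc(O)cc2)C1
F6 | step 7 | (3S,3aS,4R,8S,8aS)-6,8a-dimethyl-8-(3-methylbutanoyloxy)-3-(prop-1-en-2-yl)-1,2,3,3a,4,5,8,8a-octahydroazulen-4-yl 4-(3-methylbutanoyloxy)benzoate | CC1=C[C@H](OC(=O)CC(C)C)[C@@]2(C)CC[C@H](C(C)=C)[C@@H]2[C@H](OC(=O)c2ccc(OC(=O)CC(C)C)cc2)C1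
F7 | step 9 | (3aS,4R,8S,8aS)-6,8a-dimethyl-8-(3-methylbutanoyloxy)-3-(propan-2-ylidene)-1,2,3,3a,4,5,8,8a-octahydroazulen-4-yl 4-hydroxybenzoate | CC1=C[C@H](OC(=O)CC(C)C)[C@@]2(C)CCC(=C(C)C)[C@@H]2[C@H](OC(=O)c2ccc(O)cc2)C1
F8 | step 9 | (3R,3aS,4R,8S,8aS)-3-hydroperoxy-6,8a-dimethyl-8-(3-methylbutanoyloxy)-3-(prop-1-en-2-yl)-1,2,3,3a,4,5,8,8a-octahydroazulen-4-yl 4-hydroxybenzoate | CC1=C[C@H](OC(=O)CC(C)C)[C@@]2(C)CC[C@](OO)(C(C)=C)[C@@H]2[C@H](OC(=O)c2ccc(O)cc2)C1
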